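The isovanillate is cut between the carbonyl carbon and aromatic C-1, not at its C–O bond. Aromatic C-1 is the benzene carbon para to the methoxy-bearing C-4 and meta to the hydroxy-bearing C-3. Because C-1 is meta to that oxygen, unprotected 5-iodoguaiacol can be turned into a C,O-dimagnesiated arene whose only carbon nucleophile is C-1. Its partner holds the carbonyl carbon at the carbonic acid level, as the imidazole-1-carboxylate on the carbinol oxygen of the complete (S)-configured eleven-membered ring. One addition–elimination joins both halves and delivers the free phenol ester directly. The carbocycle arises by asymmetric propargylation, carboalumination, Negishi coupling and an 11-endo Heck macrocyclisation.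

Key step: step 8

Remark: the carbocycle is numbered C-1 (carbinol), C-2, C-3(Me)=C-4, C-5, C-6, C-7(=CH2), C-8=C-9, C-10(Me2), C-11. Compounds 1, 3, 7, 13 and both antipodes of TRIP are taken as catalogue compounds.

Step 1
Reactants: 1 methyl 3,3-dimethylpent-4-enoate
Product: 2 3,3-dimethylpent-4-enal
Conditions: DIBAL-H (1.05 equiv), CH2Cl2, −78 °C; aq Rochelle salt
Reagents that add atoms: none
Why: Partial DIBAL-H reduction of an ester, in which the tetrahedral aluminium hemiacetal persists at −78 °C and releases the aldehyde only on work-up, while the isolated vinyl group is inert.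

Step 2
Reactants: 2 3,3-dimethylpent-4-enal; 3 allenylboronic acid pinacol ester
Product: 4 (S)-6,6-dimethyloct-7-en-1-yn-4-ol
Conditions: (S)-TRIP (10 mol %), 4 Å MS, toluene, −20 °C; aq NaHCO3
Reagents that add atoms: none
Why: Chiral phosphoric acid-catalysed asymmetric propargylation (SE2' allenylboration through a closed six-membered chair), in which the (S)-TRIP phosphate binds a boronate oxygen and the formyl hydrogen and should expose the Si face of 2, setting the (S)-carbinol centre, the only stereocentre of the target.

Step 3
Reactants: 4 (S)-6,6-dimethyloct-7-en-1-yn-4-ol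
Product: 6 (1E,4R)-1-iodo-2,6,6-trimethylocta-1,7-dien-4-ol, via alkenylalane 5 (not isolated)
Conditions: Me3Al (3 equiv), Cp2ZrCl2 (25 mol %), CH2Cl2, 0 °C to rt; then I2, THF, −30 °C; aq K2CO3
Reagents that add atoms: trimethylaluminium C[Al](C)C; iodine II
Why: Negishi zirconium-catalysed carboalumination, in which syn addition of Me–Al to the terminal alkyne (methyl to the internal carbon, after in situ aluminium alkoxide formation) and iodinolysis with retention fix the (E)-trisubstituted alkene, while the hindered vinyl group on the quaternary carbon does not react and the carbinol centre is untouched.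

Step 4
Reactants: 7 3-bromobut-3-en-1-ol
Product: 8 2-bromo-4-iodobut-1-ene
Conditions: I2, PPh3, imidazole, CH2Cl2, 0 °C to rt
Reagents that add atoms: iodine II
Why: Appel-type iodination (Garegg–Samuelsson conditions), an SN2 displacement of the primary oxyphosphonium ion by iodide that leaves the alkenyl bromide untouched.

Step 5
Reactants: 8 2-bromo-4-iodobut-1-ene; 6 (1E,4R)-1-iodo-2,6,6-trimethylocta-1,7-dien-4-ol
Product: 10 (5S,7E)-11-bromo-3,3,7-trimethyldodeca-1,7,11-trien-5-ol, via homoallylic organozinc 9 (not isolated)
Conditions: 8, Zn dust (activated with 1,2-dibromoethane/TMSCl), THF, 35 °C; then 6, PdCl2(dppf) (5 mol %), THF, 0 °C to rt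
Reagents that add atoms: none
Why: Negishi coupling of a homoallylic alkylzinc iodide with an alkenyl iodide, in which oxidative addition to C(sp2)–I is much faster than to the 2-bromoalkene units, proceeds with retention of the (E)-geometry, is followed by dppf-accelerated reductive elimination ahead of β-hydride elimination, and uses a zinc reagent too weakly basic to be quenched by the free secondary alcohol on the time scale of the coupling.

Step 6
Reactants: 10 (5S,7E)-11-bromo-3,3,7-trimethyldodeca-1,7,11-trien-5-ol
Product: 11 (1S,3E,8E)-3,10,10-trimethyl-7-methylidenecycloundeca-3,8-dien-1-ol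
Conditions: Pd(OAc)2 (20 mol %), Bu4NCl, K2CO3, DMF (2 mM, syringe-pump addition of 10), 70 °C
Reagents that add atoms: none
Why: Intramolecular Mizoroki–Heck reaction (Jeffery conditions, high dilution, 11-endo mode, helped by the Thorpe–Ingold effect of the gem-dimethyl group), in which the alkenylpalladium at C-7 adds to the unsubstituted vinyl terminus C-8 and, because C-10 is quaternary, the only β-hydrogens lie on C-8, so syn elimination should give the (E)-C-8=C-9 alkene of the 1,3-diene without chain walking.

Step 7
Reactants: 11 (1S,3E,8E)-3,10,10-trimethyl-7-methylidenecycloundeca-3,8-dien-1-ol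
Product: 12 (1S,3E,8E)-3,10,10-trimethyl-7-methylidenecycloundeca-3,8-dien-1-yl 1H-imidazole-1-carboxylate
Conditions: CDI (1.5 equiv), CH2Cl2, rt; water wash
Reagents that add atoms: 1,1'-carbonyldiimidazole O=C(n1ccnc1)n1ccnc1
Why: Acyl transfer from CDI to the alcohol, which stops after one substitution because the alkyl imidazole-1-carboxylate is far less electrophilic than CDI, runs under neutral conditions that spare the triene, and leaves the C–O bond at the stereocentre intact.

Step 8
Reactants: 12 (1S,3E,8E)-3,10,10-trimethyl-7-methylidenecycloundeca-3,8-dien-1-yl 1H-imidazole-1-carboxylate; 13 5-iodo-2-methoxyphenol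
Product: 16 (1S,3E,8E)-3,10,10-trimethyl-7-methylidenecycloundeca-3,8-dien-1-yl 3-hydroxy-4-methoxybenzoate, via magnesium iodophenolate 14 (not isolated), via dimagnesiated arene 15 (not isolated)
Conditions: 13 (1.4 equiv), LiCl, MeMgCl (1.4 equiv), THF, −30 °C; i-PrMgCl (1.35 equiv), −30 °C to rt; then 12 (1.0 equiv), −40 to 0 °C; aq NH4Cl
Reagents that add atoms: none
Why: MeMgCl converts the phenol of 13 into the magnesium phenolate 14, iodine–magnesium exchange with i-PrMgCl/LiCl then gives the C,O-dimagnesiated arene 15, and its sp2 C–Mg carbon adds to the carbonyl carbon of 12, after which the tetrahedral adduct expels imidazolide and leaves the benzoate. The closest known reaction type is the ester synthesis from Grignard reagents and alkyl imidazole-1-carboxylates, combined with halogen–magnesium exchange on unprotected iodophenolates. No ring is closed and no stereocentre is formed; the C–O bond at the (S)-carbinol carbon is never broken, so its configuration is carried through unchanged. The step needs C- over O-acylation, secured because the aggregated magnesium phenolate is a poor nucleophile toward the sluggish carbamate-type carbonyl at or below 0 °C while the aryl–Mg bond is not, and because 12 is the limiting component. It also needs single addition, secured because the product ester, deactivated by the para-methoxy and meta-phenolate groups and shielded by the neopentyl-flanked secondary alkoxy group, is far less electrophilic than the acyl imidazole 12. The absence of transition metals, acids and oxidants leaves the 1,3-diene and the trisubstituted alkene of the eleven-membered ring untouched.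

Compound list
1 | methyl 3,3-dimethylpent-4-enoate | COC(=O)CC(C)(C)C=C | starting material
2 | 3,3-dimethylpent-4-enal | O=CCC(C)(C)C=C | intermediate
3 | allenylboronic acid pinacol ester (4,4,5,5-tetramethyl-2-(propa-1,2-dien-1-yl)-1,3,2-dioxaborolane) | C=C=CB1OC(C)(C)C(C)(C)O1 | starting material
4 | (S)-6,6-dimethyloct-7-en-1-yn-4-ol | C=CC(C)(C)C[C@@H](O)CC#C | intermediate
5 | (E)-alkenyl(dimethyl)alane of 4, carried as its O-dimethylaluminium alkoxide | C=CC(C)(C)C[C@@H](O[Al](C)C)C/C(C)=C/[Al](C)C | intermediate
6 | (1E,4R)-1-iodo-2,6,6-trimethylocta-1,7-dien-4-ol (same spatial arrangement as 4; the descriptor changes only because iodine raises the CIP rank of the alkenyl branch) | C=CC(C)(C)C[C@@H](O)C/C(C)=C/I | intermediate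
7 | 3-bromobut-3-en-1-ol | C=C(Br)CCO | starting material
8 | 2-bromo-4-iodobut-1-ene | C=C(Br)CCI | intermediate
9 | (3-bromobut-3-en-1-yl)zinc iodide | C=C(Br)CC[Zn]I | intermediate
10 | (5S,7E)-11-bromo-3,3,7-trimethyldodeca-1,7,11-trien-5-ol | C=CC(C)(C)C[C@@H](O)C/C(C)=C/CCC(Br)=C | intermediate
11 | (1S,3E,8E)-3,10,10-trimethyl-7-methylidenecycloundeca-3,8-dien-1-ol | C=C1/C=C/C(C)(C)C[C@@H](O)C/C(C)=C/CC1 | intermediate
12 | (1S,3E,8E)-3,10,10-trimethyl-7-methylidenecycloundeca-3,8-dien-1-yl 1H-imidazole-1-carboxylate | C=C1/C=C/C(C)(C)C[C@@H](OC(=O)n2ccnc2)C/C(C)=C/CC1 | intermediate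
13 | 5-iodo-2-methoxyphenol | COc1ccc(I)cc1O | starting material
14 | chloromagnesium 5-iodo-2-methoxyphenolate | COc1ccc(I)cc1O[Mg]Cl | intermediate
15 | chloromagnesium 5-(chloromagnesio)-2-methoxyphenolate | COc1ccc([Mg]Cl)cc1O[Mg]Cl | intermediate
16 | (1S,3E,8E)-3,10,10-trimethyl-7-methylidenecycloundeca-3,8-dien-1-yl 3-hydroxy-4-methoxybenzoate | C=C1/C=C/C(C)(C)C[C@@H](OC(=O)c2ccc(OC)c(O)c2)C/C(C)=C/CC1 | target

Total step count: 8. Longest linear sequence: 7 (steps 1, 2, 3, 5, 6, 7, 8).

Steps most likely to fail

Step 6 (macrocyclic Heck reaction). Intermolecular coupling to oligomers and catalyst decay may outrun the strained 11-endo insertion.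
- The fallback sets out from 10, comes back at 11, and closes the same C-7–C-8 bond by carbonyl addition.
- Compound 10 is silylated (TBSCl, imidazole) to the O-TBS ether of 10 F1.
- The monosubstituted vinyl group is hydroborated selectively (9-BBN; NaOH, H2O2) to the primary alcohol F2.
- Dess–Martin oxidation gives the aldehyde F3.
- A Nozaki–Hiyama–Kishi macrocyclisation (CrCl2, cat. NiCl2, DMF, high dilution) gives the macrocyclic allylic alcohol F4 as an inconsequential mixture of epimers at C-8.
- Dehydration with Martin sulfurane, for which only the C-9 hydrogens are available, gives the O-TBS ether of 11 F5, and TBAF returns 11.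

Step 8 (key step). Three things may erode the union: incomplete iodine–magnesium exchange on the electron-rich phenolate followed by isopropyl transfer, competing acylation at the phenolate oxygen, and a second aryl addition to the product ester.
- The fallback sets out from 11 (together with 13), comes back at 16, and builds the same aryl–carbonyl bond by CO insertion.
- Compound 13 is silylated (TBSCl, imidazole) to tert-butyl(5-iodo-2-methoxyphenoxy)dimethylsilane F6.
- Palladium-catalysed alkoxycarbonylation of F6 with 11 (Pd(OAc)2, Xantphos, CO 1 atm, Et3N, toluene, 80 °C) gives the O-TBS ether of 16 F7.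
- TBAF buffered with AcOH releases 16.

Step 2 (asymmetric propargylation). Facial discrimination may be insufficient for an α-unbranched aliphatic aldehyde, which would compromise the single-enantiomer requirement.
- The fallback sets out from 2, comes back at 4, and secures the centre by resolution.
- Corey–Chaykovsky methylenation (Me3SI, NaH, DMSO–THF) gives racemic 2-(2,2-dimethylbut-3-en-1-yl)oxirane F8.
- Hydrolytic kinetic resolution with (R,R)-(salen)Co(III)OAc and 0.55 equiv of water should leave (R)-2-(2,2-dimethylbut-3-en-1-yl)oxirane F9.
- Opening at the terminal carbon with lithium acetylide–ethylenediamine complex in DMSO gives 4 with the C–O bond at the stereocentre untouched.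

Further compounds
F1 | step 6 | O-TBS ether of 10 | C=CC(C)(C)C[C@@H](O[Si](C)(C)C(C)(C)C)C/C(C)=C/CCC(Br)=C
F2 | step 6 | primary alcohol from anti-Markovnikov hydration of the vinyl group of F1 | OCCC(C)(C)C[C@@H](O[Si](C)(C)C(C)(C)C)C/C(C)=C/CCC(Br)=C
F3 | step 6 | aldehyde from oxidation of F2 | O=CCC(C)(C)C[C@@H](O[Si](C)(C)C(C)(C)C)C/C(C)=C/CCC(Br)=C
F4 | step 6 | macrocyclic allylic alcohol (C-8 hydroxy, epimer mixture at C-8, C-1 O-TBS) | C=C1C(O)CC(C)(C)C[C@@H](O[Si](C)(C)C(C)(C)C)C/C(C)=C/CC1
F5 | step 6 | O-TBS ether of 11 | C=C1/C=C/C(C)(C)C[C@@H](O[Si](C)(C)C(C)(C)C)C/C(C)=C/CC1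
F6 | step 8 | tert-butyl(5-iodo-2-methoxyphenoxy)dimethylsilane | COc1ccc(I)cc1O[Si](C)(C)C(C)(C)C
F7 | step 8 | O-TBS ether of 16 | C=C1/C=C/C(C)(C)C[C@@H](OC(=O)c2ccc(OC)c(O[Si](C)(C)C(C)(C)C)c2)C/C(C)=C/CC1
F8 | step 2 | racemic 2-(2,2-dimethylbut-3-en-1-yl)oxirane | C=CC(C)(C)CC1CO1
F9 | step 2 | (R)-2-(2,2-dimethylbut-3-en-1-yl)oxirane | C=CC(C)(C)C[C@@H]1CO1
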